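**Plan**

- The target is the (3S,4S,5R)-lactone with ring atoms O1, C2 (C=O), C3 (ring A benzyl), C4 (CH2OH) and C5 (ring B). It is 3,4-cis and 4,5-trans.
- Enabling feature: C3 is alpha to C2 and bonded to C4, and the CH2OH carbon on C4 lies outside the ring. A C3 radical can therefore attack a vinyl group on C5 in a 5-exo sense, and the CH2 radical this leaves can take its oxygen from O2.
- Cuts, in order: CH2–OH and C3–C4 (radical step, C2 held as an acetal), then O1–C2 (iodoacetalisation), then C5–vinyl (Grignard) and the C2=C3 enol ether bond (Wittig).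
- Forward: vanillin gives the (R)-1-arylallyl alcohol and eugenol gives the 3-aryl enol ether. NIS joins them at O1–C2. The oxolane, the only ring made, closes in the radical step, and C2 is then oxidised to the lactone.
- Stereochemistry: C5 comes from a lipase resolution. C4 is set trans to C5 during ring closure. C3 is biased cis in the closure and fixed finally by kinetic protonation of the lactone enolate anti to the C4 arm.

Key step: step 9

Remark: lactone numbering (O1, C2–C5) is used for every cyclic compound. The enol ether geometry, the carbon–iodine centre and the acetal or lactol centre at C2 are mixtures of no consequence, because all are erased later, so they are left open in the SMILES.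

**Step 1**
Reactants: 1 vanillin
Product: 2 4-(tert-butyldimethylsilyloxy)-3-methoxybenzaldehyde
Conditions: TBSCl, imidazole, DMF, 0 °C to rt
Reagents that add atoms: tert-butyldimethylsilyl chloride, C[Si](C)(Cl)C(C)(C)C
Why: Imidazole-promoted O-silylation of a phenol; the aryl TBS ether should tolerate Grignard, radical, weak-acid and amide-base conditions and leaves with buffered fluoride at the end.

**Step 2**
Reactants: 2 silylated vanillin; 3 vinylmagnesium bromide
Product: 4 rac-1-[4-(tert-butyldimethylsilyloxy)-3-methoxyphenyl]prop-2-en-1-ol
Conditions: THF, −78 to 0 °C; aq. NH4Cl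
Reagents that add atoms: vinylmagnesium bromide (3), C=C[Mg]Br
Why: Grignard 1,2-addition to a non-enolisable aldehyde; the future C5 carbinol centre forms racemic and is resolved in step 3.

**Step 3**
Reactants: 4 racemic allylic alcohol
Product: 5 (R)-1-[4-(tert-butyldimethylsilyloxy)-3-methoxyphenyl]prop-2-en-1-yl acetate
Conditions: immobilised Candida antarctica lipase B (Novozym 435), vinyl acetate, MTBE, 30 °C, stopped just short of half conversion
Reagents that add atoms: vinyl acetate, C=COC(C)=O
Why: Lipase-catalysed kinetic resolution by irreversible transesterification; with aryl as the large and vinyl as the medium group the enzyme should acylate the (R)-alcohol, so the wanted enantiomer is collected as the acetate and the untouched (S)-alcohol is removed by chromatography.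

**Step 4**
Reactants: 5 (R)-acetate
Product: 6 (R)-1-[4-(tert-butyldimethylsilyloxy)-3-methoxyphenyl]prop-2-en-1-ol
Conditions: iBu2AlH, CH2Cl2, −78 °C; aq. potassium sodium tartrate
Reagents that add atoms: none
Why: Reductive ester cleavage at the acyl carbon leaves the C–O bond of the stereocentre untouched and avoids the carbonate or alkoxide media that strip aryl silyl ethers.

**Step 5**
Reactants: 7 eugenol
Product: 8 (4-allyl-2-methoxyphenoxy)(tert-butyl)dimethylsilane
Conditions: TBSCl, imidazole, DMF, 0 °C to rt
Reagents that add atoms: tert-butyldimethylsilyl chloride, C[Si](C)(Cl)C(C)(C)C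
Why: Imidazole-promoted O-silylation of a phenol, giving ring A the same protecting group as ring B so that both leave together.

**Step 6**
Reactants: 8 silylated eugenol
Product: 10 2-[4-(tert-butyldimethylsilyloxy)-3-methoxyphenyl]acetaldehyde, via vicinal diol 9 (not isolated)
Conditions: OsO4 (cat.), NaIO4, 2,6-lutidine, dioxane–H2O, rt
Reagents that add atoms: osmium tetroxide (catalytic oxygen carrier), O=[Os](=O)(=O)=O; sodium periodate (terminal oxidant), [Na+].[O-]I(=O)(=O)=O
Why: Lemieux–Johnson cleavage (catalytic dihydroxylation, then periodate glycol fission) of the only alkene; the lutidine buffer keeps the medium near neutral, and the method spares the electron-rich ring that ozone could attack.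

**Step 7**
Reactants: 10 arylacetaldehyde
Product: 11 tert-butyl[2-methoxy-4-(3-methoxyprop-2-en-1-yl)phenoxy]dimethylsilane (methyl enol ether of the 3-arylpropanal, E/Z mixture)
Conditions: Ph3P(CH2OMe)Cl, KN(SiMe3)2 (slight deficit), THF, 0 °C; then 10, −78 °C to rt
Reagents that add atoms: (methoxymethyl)triphenylphosphonium chloride, COC[P+](c1ccccc1)(c1ccccc1)c1ccccc1.[Cl-]
Why: Wittig methoxymethylenation; the aldehyde is added cold to a solution free of excess base to limit enolisation, and the alkene geometry is irrelevant because both carbons become centres that are erased later.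

**Step 8**
Reactants: 6 (R)-allylic alcohol; 11 enol ether
Product: 12 mixed acetal of 2-iodo-3-[4-(tert-butyldimethylsilyloxy)-3-methoxyphenyl]propanal with methanol and with alcohol 6 (R at the allylic carbon)
Conditions: NIS, molecular sieves 4A, CH2Cl2, −78 to −20 °C, dark
Reagents that add atoms: N-iodosuccinimide, O=C1CCC(=O)N1I
Why: Iodoalkoxylation of an enol ether, the haloacetal synthesis of the Ueno–Stork sequence, in which NIS attacks the electron-rich double bond at C3 and alcohol 6 captures the oxocarbenium ion at C2 under neutral conditions that leave C5 untouched; the iodide is preferred to the bromide because halogen abstraction in step 9 must compete with O2 for the tin radical.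

**Step 9**
Reactants: 12 iodoacetal; 13 dioxygen
Product: 15 (3S,4S,5R)-4-hydroxymethyl-2-methoxyoxolane bearing the silylated ring A benzyl group at C3 and the silylated ring B at C5, via hydroperoxide 14 (not isolated)
Conditions: Bu3SnH (syringe pump), slow stream of dry air, dilute toluene, 25 °C; then PPh3, 25 °C; tin residues removed by MeCN/hexane partition
Reagents that add atoms: dioxygen (13), O=O
Why: Bu3Sn radicals take the iodine atom from 12, the secondary C3 radical adds to the inner vinyl carbon to make C3–C4, the primary CH2 radical left outside the ring combines with O2 to make the CH2–O bond, the peroxyl radical takes hydrogen from Bu3SnH to carry the chain, and PPh3 reduces hydroperoxide 14 to 15. The closest known reaction type is this very one, the aerobic (oxygenative) tin hydride version of the Ueno–Stork cyclisation of allylic haloacetals. The oxolane ring closes 5-exo-trig, a mode favoured over 6-endo by the short C–O bonds of the O1 tether and by the unsubstituted vinyl terminus, and made possible by holding C2 as an acetal, since an ester link would prefer a conformation that keeps radical and alkene apart. C4 is set by C5: in the chair-like transition state ring B sits pseudo-equatorial to avoid allylic strain with the vinyl group, so the new CH2 arm should end up trans to ring B for either C2 epimer. C3 is set only by the modest preference of 1-substituted hexenyl radicals for the cis-1,5 product, so 3,4-cis 15 should be the main isomer, and its C3 epimer is carried along because step 13 resets that centre. The step needs ring closure to beat O2 capture at C3 and O2 capture to beat hydrogen transfer at the primary radical: the weak carbon–iodine bond lets Bu3Sn radicals engage 12 although O2 also scavenges them, the oxygen-containing, doubly branched tether makes the closure fast while a slow air feed keeps dissolved O2 low, and slow addition keeps Bu3SnH too dilute to reduce the unhindered primary radical.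

**Step 10**
Reactants: 15 primary alcohol
Product: 16 tert-butyldiphenylsilyl ether of 15
Conditions: TBDPSCl, imidazole, CH2Cl2, rt
Reagents that add atoms: tert-butyldiphenylsilyl chloride, CC(C)(C)[Si](Cl)(c1ccccc1)c1ccccc1
Why: Standard silylation of a primary alcohol; masking it stops the C4 arm from closing onto C2 once the acetal is opened (which would lead to the isomeric lactone), and TBDPS outlasts the aqueous acid of step 11, adds bulk for step 13 and still leaves with fluoride.

**Step 11**
Reactants: 16 methyl acetal
Product: 17 lactol (2-hydroxyoxolane; mixture at C2 and C3; 4S,5R)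
Conditions: AcOH–THF–H2O, 45 °C
Reagents that add atoms: water, O
Why: Acid-catalysed acetal hydrolysis through the cyclic oxocarbenium ion; acetic acid suffices for a 2-alkoxyoxolane but should be too weak to ionise the benzylic C5–O bond or the silyl ethers, and any C3 epimerisation through the open hydroxy aldehyde is harmless because step 13 resets C3.

**Step 12**
Reactants: 17 lactol
Product: 18 lactone (4S,5R; both C3 epimers)
Conditions: Ag2CO3 on Celite, toluene, 110 °C
Reagents that add atoms: none
Why: Fétizon oxidation of a lactol on a neutral heterogeneous surface, so that C4, C5 and the silyl ethers persist; with C2 now trigonal, any minor 4,5-cis material from step 9 can be removed by chromatography.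

**Step 13**
Reactants: 18 lactone (C3 epimers)
Product: 20 (3S,4S,5R)-3-[4-(tert-butyldimethylsilyloxy)-3-methoxybenzyl]-5-[4-(tert-butyldimethylsilyloxy)-3-methoxyphenyl]-4-(tert-butyldiphenylsilyloxymethyl)oxolan-2-one, via lithium enolate 19 (not isolated)
Conditions: LiN(iPr)2 (commercial solution), THF, −78 °C; then 2,6-di-tert-butyl-4-methylphenol in THF, −78 °C; cold pH 7 buffer
Reagents that add atoms: none
Why: Deprotonation and kinetic protonation of a lactone enolate, the established way from trans to cis alpha,beta-disubstituted butyrolactones; both C3 epimers converge on planar enolate 19, and the hindered phenol should deliver its proton to the face opposite the bulky C4 arm, which places the benzyl group cis to that arm (3S).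

**Step 14**
Reactants: 20 tris-silylated lactone
Product: 21 (3S,4S,5R)-3-(4-hydroxy-3-methoxybenzyl)-5-(4-hydroxy-3-methoxyphenyl)-4-(hydroxymethyl)oxolan-2-one (target)
Conditions: Bu4NF, AcOH (excess over fluoride), THF, 0 °C to rt
Reagents that add atoms: none
Why: Fluoride desilylation of all three silyl ethers in one operation; the excess acetic acid keeps the freed phenols protonated, which should suppress enolisation at C3, expulsion of the lactone carboxylate from C5 through a quinone methide, and acyl migration to the primary alcohol.

**Compound list**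

1 | vanillin | COc1cc(C=O)ccc1O | starting material
2 | 4-(tert-butyldimethylsilyloxy)-3-methoxybenzaldehyde | COc1cc(C=O)ccc1O[Si](C)(C)C(C)(C)C | intermediate
3 | vinylmagnesium bromide | C=C[Mg]Br | starting material
4 | rac-1-[4-(tert-butyldimethylsilyloxy)-3-methoxyphenyl]prop-2-en-1-ol | COc1cc(C(O)C=C)ccc1O[Si](C)(C)C(C)(C)C | intermediate
5 | (R)-1-[4-(tert-butyldimethylsilyloxy)-3-methoxyphenyl]prop-2-en-1-yl acetate | CC(=O)O[C@@H](c1ccc(O[Si](C)(C)C(C)(C)C)c(OC)c1)C=C | intermediate
6 | (R)-1-[4-(tert-butyldimethylsilyloxy)-3-methoxyphenyl]prop-2-en-1-ol | O[C@@H](c1ccc(O[Si](C)(C)C(C)(C)C)c(OC)c1)C=C | intermediate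
7 | eugenol | COc1cc(CC=C)ccc1O | starting material
8 | (4-allyl-2-methoxyphenoxy)(tert-butyl)dimethylsilane | COc1cc(CC=C)ccc1O[Si](C)(C)C(C)(C)C | intermediate
9 | rac-3-[4-(tert-butyldimethylsilyloxy)-3-methoxyphenyl]propane-1,2-diol (not isolated) | COc1cc(CC(O)CO)ccc1O[Si](C)(C)C(C)(C)C | intermediate
10 | 2-[4-(tert-butyldimethylsilyloxy)-3-methoxyphenyl]acetaldehyde | COc1cc(CC=O)ccc1O[Si](C)(C)C(C)(C)C | intermediate
11 | methyl enol ether of the 3-arylpropanal (E/Z) | COC=CCc1ccc(O[Si](C)(C)C(C)(C)C)c(OC)c1 | intermediate
12 | mixed methyl (R)-1-arylallyl acetal of 2-iodo-3-arylpropanal (mixture at C2 and C3) | IC(Cc1ccc(O[Si](C)(C)C(C)(C)C)c(OC)c1)C(OC)O[C@@H](c1ccc(O[Si](C)(C)C(C)(C)C)c(OC)c1)C=C | intermediate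
13 | dioxygen | O=O | starting material
14 | (3S,4S,5R)-4-hydroperoxymethyl-2-methoxyoxolane (C2 epimers; main C3 epimer drawn; not isolated) | COc1cc(C[C@@H]2C(OC)O[C@@H](c3ccc(O[Si](C)(C)C(C)(C)C)c(OC)c3)[C@@H]2COO)ccc1O[Si](C)(C)C(C)(C)C | intermediate
15 | (3S,4S,5R)-4-hydroxymethyl-2-methoxyoxolane (C2 epimers; main C3 epimer drawn) | COc1cc(C[C@@H]2C(OC)O[C@@H](c3ccc(O[Si](C)(C)C(C)(C)C)c(OC)c3)[C@@H]2CO)ccc1O[Si](C)(C)C(C)(C)C | intermediate
16 | tert-butyldiphenylsilyl ether of 15 | COc1cc(C[C@@H]2C(OC)O[C@@H](c3ccc(O[Si](C)(C)C(C)(C)C)c(OC)c3)[C@@H]2CO[Si](c3ccccc3)(c3ccccc3)C(C)(C)C)ccc1O[Si](C)(C)C(C)(C)C | intermediate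
17 | lactol (4S,5R; mixture at C2 and C3) | COc1cc(CC2C(O)O[C@@H](c3ccc(O[Si](C)(C)C(C)(C)C)c(OC)c3)[C@@H]2CO[Si](c3ccccc3)(c3ccccc3)C(C)(C)C)ccc1O[Si](C)(C)C(C)(C)C | intermediate
18 | lactone (4S,5R; both C3 epimers) | COc1cc(CC2C(=O)O[C@@H](c3ccc(O[Si](C)(C)C(C)(C)C)c(OC)c3)[C@@H]2CO[Si](c3ccccc3)(c3ccccc3)C(C)(C)C)ccc1O[Si](C)(C)C(C)(C)C | intermediate
19 | lithium enolate of 18 (not isolated) | [Li+].COc1cc(CC2=C([O-])O[C@@H](c3ccc(O[Si](C)(C)C(C)(C)C)c(OC)c3)[C@@H]2CO[Si](c3ccccc3)(c3ccccc3)C(C)(C)C)ccc1O[Si](C)(C)C(C)(C)C | intermediate
20 | (3S,4S,5R)-tris-silylated lactone (3,4-cis, 4,5-trans) | COc1cc(C[C@@H]2C(=O)O[C@@H](c3ccc(O[Si](C)(C)C(C)(C)C)c(OC)c3)[C@@H]2CO[Si](c3ccccc3)(c3ccccc3)C(C)(C)C)ccc1O[Si](C)(C)C(C)(C)C | intermediate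
21 | (3S,4S,5R)-3-(4-hydroxy-3-methoxybenzyl)-5-(4-hydroxy-3-methoxyphenyl)-4-(hydroxymethyl)oxolan-2-one | COc1cc(C[C@@H]2C(=O)O[C@@H](c3ccc(O)c(OC)c3)[C@@H]2CO)ccc1O | target

Total step count: 14.
Longest linear sequence: 11 steps from vanillin (steps 1–4 and 8–14).

**Steps most likely to fail**

Step 9. Oxygen may capture the C3 radical before the ring closes. The tin hydride may be burnt by O2 without sustaining the chain. The peroxyl radical may also abstract the weak C5–H.
- The fallback separates ring closure from oxygenation and sets out from 12.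
- Under argon, 12 is isomerised by iodine atom transfer ((Bu3Sn)2 cat., visible light, benzene). This makes the same C3–C4 bond by the same 5-exo closure and gives the 4-iodomethyl oxolane F1.
- F1 is a primary iodide with nothing left to cyclise. It is hydroxylated with Bu3SnH under dry air, followed by PPh3.
- The sequence rejoins the route at 15.

Step 13. Facial selectivity may be eroded by proton return from the diisopropylamine bound to the enolate, or by equilibration before the quench is complete.
- The fallback replaces ionic by radical hydrogen delivery and sets out from 18.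
- Enolate 19 is trapped with PhSeCl to give the alpha-phenylselanyl lactone F2.
- Treating F2 with (Me3Si)3SiH and Et3B (trace air, toluene, −20 °C) generates the planar C3 radical. This radical should take hydrogen from the bulky silane on the face opposite the C4 arm.
- The sequence rejoins the route at 20.

Step 14. A transient phenoxide may expel the carboxylate from C5. C3 may epimerise, or the acyl group may migrate, during the slower loss of the TBDPS group.
- The fallback moves the fluoride step ahead of the step that sets C3, so that stereochemical erosion there costs nothing. It sets out from 18.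
- Bu4NF/AcOH gives the triol lactone F3 as C3 epimers.
- Me3SiCl/imidazole converts it into the tris(trimethylsilyl) ether F4.
- LiN(iPr)2 at −78 °C gives its lithium enolate F5. The amide is known to coexist with silylating agents at this temperature.
- The hindered phenol then gives the 3,4-cis tris(trimethylsilyl) lactone F6.
- The labile silyl groups are solvolysed with citric acid in MeOH, without fluoride or base, and the sequence rejoins the route at 21.

**Further compounds**

F1 | step 9 | 4-iodomethyl-2-methoxyoxolane with the same relative and absolute configuration as 15 (C2 epimers) | COc1cc(C[C@@H]2C(OC)O[C@@H](c3ccc(O[Si](C)(C)C(C)(C)C)c(OC)c3)[C@@H]2CI)ccc1O[Si](C)(C)C(C)(C)C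
F2 | step 13 | 3-phenylselanyl derivative of lactone 18 (C3 open) | COc1cc(CC2([Se]c3ccccc3)C(=O)O[C@@H](c3ccc(O[Si](C)(C)C(C)(C)C)c(OC)c3)[C@@H]2CO[Si](c3ccccc3)(c3ccccc3)C(C)(C)C)ccc1O[Si](C)(C)C(C)(C)C
F3 | step 14 | fully desilylated lactone (4S,5R; both C3 epimers) | COc1cc(CC2C(=O)O[C@@H](c3ccc(O)c(OC)c3)[C@@H]2CO)ccc1O
F4 | step 14 | tris(trimethylsilyl) ether of F3 | COc1cc(CC2C(=O)O[C@@H](c3ccc(O[Si](C)(C)C)c(OC)c3)[C@@H]2CO[Si](C)(C)C)ccc1O[Si](C)(C)C
F5 | step 14 | lithium enolate of F4 | [Li+].COc1cc(CC2=C([O-])O[C@@H](c3ccc(O[Si](C)(C)C)c(OC)c3)[C@@H]2CO[Si](C)(C)C)ccc1O[Si](C)(C)C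
F6 | step 14 | (3S,4S,5R)-tris(trimethylsilyl) lactone | COc1cc(C[C@@H]2C(=O)O[C@@H](c3ccc(O[Si](C)(C)C)c(OC)c3)[C@@H]2CO[Si](C)(C)C)ccc1O[Si](C)(C)C
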